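The plan cuts the two ring C–O bonds that end at methyl-bearing carbons: lactone O4–C4 and peroxide O–C6 (lactone ring C1(=O)–C2–C3–C4–O4; 1,2-dioxane ring C3–C4–C5–C6–O–O). Because C4 and C6 each carry a methyl group and an oxygen, both can come from C=CH2 groups. One treatment with Hg(OAc)2 lets the C3 hydroperoxide close the dioxane on C6 and the carboxyl group close the cis-fused lactone on C4. NaBH4 then turns both CH2Hg groups into the methyl groups. The precursor is the open-chain (3R)-3-hydroperoxy acid with two 1,1-disubstituted alkenes, made by a Schenck ene reaction of an achiral (E)-triene acid and then resolved.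

Key step: step 8

Remark on labels: C1–C6 are the acid-chain atoms named above; in the ring numbering of the bicycle C3 becomes C7a, C4 becomes C4a and C6 becomes C3. The target is (3R,4aR,7aR).
Assumption: the (3R) fraction of step 7 is identified on a small sample by reduction with PPh3 to the β-hydroxy acid and Mosher ester analysis.

Step 1
Reactants: 1 (9-bromononyl)benzene; 2 2,3-dibromopropene
Product: 4 2-bromo-12-phenyldodec-1-ene, via (9-phenylnonyl)magnesium bromide 3 (not isolated)
Conditions: Mg, THF, 25–45 °C; then 2, CuI (5 mol%), THF, −20 °C to rt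
Reagents that add atoms: none
Why: Grignard formation followed by copper-catalysed allylic substitution, in which the alkyl Grignard reagent displaces the allylic bromide of 2 (direct and allylic-shift attack give the same product) while the vinylic C–Br bond stays intact; no stereocentre is involved.

Step 2
Reactants: 4 2-bromo-12-phenyldodec-1-ene; 5 3-bromo-1-(trimethylsilyl)prop-1-yne
Product: 7 trimethyl(4-methylidene-14-phenyltetradec-1-yn-1-yl)silane, via (12-phenyldodec-1-en-2-yl)magnesium bromide 6 (not isolated)
Conditions: Mg, THF, 50 °C; then 5, CuBr·SMe2 (10 mol%), THF, −30 °C to rt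
Reagents that add atoms: none
Why: Copper-catalysed coupling of an alkenyl Grignard reagent with a propargylic bromide, in which the silyl group shields the alkyne terminus so that substitution takes place at the CH2Br carbon and gives the skipped enyne and not an allene; no stereocentre.

Step 3
Reactants: 7 trimethyl(4-methylidene-14-phenyltetradec-1-yn-1-yl)silane
Product: 8 (11-methylidenetetradec-13-yn-1-yl)benzene
Conditions: K2CO3, MeOH, 0 °C to rt
Reagents that add atoms: none
Why: Base-mediated protodesilylation of an alkynylsilane by methanol, mild enough to leave the 1,4-enyne unisomerised; no stereocentre.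

Step 4
Reactants: 8 (11-methylidenetetradec-13-yn-1-yl)benzene; 9 oxirane
Product: 12 (3E)-4-methyl-6-methylidene-16-phenylhexadec-3-en-1-ol, via dimethyl alkenylalane 10 (not isolated), via lithium alkenylalanate 11 (not isolated)
Conditions: Me3Al (2 equiv), Cp2ZrCl2 (25 mol%), CH2Cl2, 0 °C to rt; volatiles removed; n-BuLi, hexane–THF, 0 °C; 9, THF, 0 °C to rt; aq. HCl
Reagents that add atoms: trimethylaluminium, C[Al](C)C
Why: Negishi zirconium-catalysed methylalumination adds CH3 and Al syn across the terminal alkyne (CH3 to the inner carbon), and the butyl ate complex of the alkenylalane opens oxirane with retention of alkene geometry, which fixes the (E) trisubstituted alkene with C2 cis to the C4 methyl while the 1,1-disubstituted alkene stays untouched.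

Step 5
Reactants: 12 (3E)-4-methyl-6-methylidene-16-phenylhexadec-3-en-1-ol
Product: 14 (3E)-4-methyl-6-methylidene-16-phenylhexadec-3-enoic acid, via the corresponding aldehyde 13 (not isolated)
Conditions: CrO3, H2SO4, H2O, acetone, 0 °C
Reagents that add atoms: water, O
Why: Jones oxidation of a primary alcohol through the aldehyde hydrate, which at 0 °C is faster than migration of the β,γ-alkene into conjugation; no stereocentre.

Step 6
Reactants: 14 (3E)-4-methyl-6-methylidene-16-phenylhexadec-3-enoic acid
Product: 15 rac-3-hydroperoxy-4-methylidene-6-(10-phenyldecyl)hept-6-enoic acid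
Conditions: O2, tetraphenylporphyrin (cat.), visible light, CH2Cl2, −20 °C, stopped when 14 is consumed; chromatography on silica
Reagents that add atoms: dioxygen, O=O
Why: Schenck ene reaction, in which singlet oxygen attacks the only trisubstituted alkene on its more crowded side, bonds to C3 and takes a hydrogen from the C4 methyl group, so that the alkene moves to C4=CH2 and C3 is created as a racemate; the 1,1-disubstituted alkene reacts far more slowly, and the conjugated tertiary hydroperoxide that arises from hydrogen transfer from C2 is expected as the chief by-product and is separated by chromatography.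

Step 7
Reactants: 15 rac-3-hydroperoxy-4-methylidene-6-(10-phenyldecyl)hept-6-enoic acid
Product: 16 (3R)-3-hydroperoxy-4-methylidene-6-(10-phenyldecyl)hept-6-enoic acid
Conditions: preparative HPLC, amylose tris(3,5-dimethylphenylcarbamate) on silica, hexane/i-PrOH/AcOH, rt
Reagents that add atoms: none
Why: Chromatographic resolution of enantiomers on a polysaccharide chiral stationary phase, an established way to obtain single enantiomers of allylic hydroperoxy acids without touching the O–O bond; no stereocentre is formed and the (3R) fraction is collected.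

Step 8
Reactants: 16 (3R)-3-hydroperoxy-4-methylidene-6-(10-phenyldecyl)hept-6-enoic acid
Product: 18 (3R,4aR,7aR)-3,4a-bis[(acetyloxymercurio)methyl]-3-(10-phenyldecyl)tetrahydro-3H-furo[3,2-c][1,2]dioxin-6(4H)-one, via monocyclic dioxane mercurial 17 (not isolated)
Conditions: Hg(OAc)2 (1.05 equiv), CH2Cl2, 0 °C, dark; then Hg(OAc)2 (1.15 equiv), 0 °C to rt; filtered, concentrated, used crude
Reagents that add atoms: mercury diacetate, CC(=O)O[Hg]OC(C)=O
Why: Proposed new method: Hg(OAc)2 (divalent mercury) turns each 1,1-disubstituted alkene into a mercurinium ion that an internal oxygen nucleophile opens anti at the tertiary carbon with loss of acetic acid; the closest known reactions are the cycloperoxymercuration of alkenyl hydroperoxides and the mercuri-lactonisation of γ,δ-unsaturated acids, which have not been run together on one substrate in one flask. The C3 hydroperoxide closes the 1,2-dioxane on C6 through a chair-like 6-exo-trig transition state (giving 17), and the carboxyl group then closes the γ-lactone on C4 by 5-exo-trig attack. The step needs the dioxane to close first, and the substrate should secure this: C6=CH2 is an unperturbed dialkyl alkene met by the more nucleophilic hydroperoxide, whereas C4=CH2 is deactivated by the allylic C3–O bond; adding the mercury salt in two portions supports this order, and a lactone closed early on the wrong face can reopen because acyloxymercuration is reversible in the acetic acid set free. C4 is controlled by C3, since on the dioxane ring of 17 the acetic acid arm reaches the exocyclic alkene only from its own face, which gives the cis ring fusion. C6 is set in the chair that holds the C3 arm and the 10-phenyldecyl chain equatorial and the mercurated methylene axial, which places the future C6 methyl cis to the lactone oxygen as in the target; this preference is expected to be modest, so some C6 epimer has to be removed after step 9. Competing modes (7-exo attack of the carboxyl group on C6, endo attack at either CH2 terminus) would pass through a larger ring or a primary cationic centre and are not expected to interfere.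

Step 9
Reactants: 18 (3R,4aR,7aR)-3,4a-bis[(acetyloxymercurio)methyl]-3-(10-phenyldecyl)tetrahydro-3H-furo[3,2-c][1,2]dioxin-6(4H)-one
Product: 19 (3R,4aR,7aR)-3,4a-dimethyl-3-(10-phenyldecyl)tetrahydro-3H-furo[3,2-c][1,2]dioxin-6(4H)-one (target)
Conditions: NaBH4 (excess), aq. NaOH (1 M), CH2Cl2, 0 °C, short contact; then aq. NH4Cl; chromatography
Reagents that add atoms: none
Why: Hydridodemercuration, in which borohydride exchanges each C–Hg bond for C–H through short-lived primary radicals on the exocyclic CH2 groups, so that the three stereocentres are not touched and both methyl groups appear; cold, concentrated hydride should keep the radical next to the peroxide from attacking the O–O bond, and the C6 epimer carried from step 8 is removed here.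

Compound list
1 | (9-bromononyl)benzene | BrCCCCCCCCCc1ccccc1 | starting material
2 | 2,3-dibromopropene | BrCC(Br)=C | starting material
3 | (9-phenylnonyl)magnesium bromide | Br[Mg]CCCCCCCCCc1ccccc1 | intermediate (not isolated)
4 | 2-bromo-12-phenyldodec-1-ene | BrC(=C)CCCCCCCCCCc1ccccc1 | intermediate
5 | 3-bromo-1-(trimethylsilyl)prop-1-yne | C[Si](C)(C)C#CCBr | starting material
6 | (12-phenyldodec-1-en-2-yl)magnesium bromide | Br[Mg]C(=C)CCCCCCCCCCc1ccccc1 | intermediate (not isolated)
7 | trimethyl(4-methylidene-14-phenyltetradec-1-yn-1-yl)silane | C[Si](C)(C)C#CCC(=C)CCCCCCCCCCc1ccccc1 | intermediate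
8 | (11-methylidenetetradec-13-yn-1-yl)benzene | C#CCC(=C)CCCCCCCCCCc1ccccc1 | intermediate
9 | oxirane | C1CO1 | starting material
10 | dimethyl[(1E)-2-methyl-4-methylidene-14-phenyltetradec-1-en-1-yl]alumane | C[Al](C)/C=C(\C)CC(=C)CCCCCCCCCCc1ccccc1 | intermediate (not isolated)
11 | lithium butyl(dimethyl)[(1E)-2-methyl-4-methylidene-14-phenyltetradec-1-en-1-yl]aluminate | [Li+].CCCC[Al-](C)(C)/C=C(\C)CC(=C)CCCCCCCCCCc1ccccc1 | intermediate (not isolated)
12 | (3E)-4-methyl-6-methylidene-16-phenylhexadec-3-en-1-ol | OCC/C=C(\C)CC(=C)CCCCCCCCCCc1ccccc1 | intermediate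
13 | (3E)-4-methyl-6-methylidene-16-phenylhexadec-3-enal | O=CC/C=C(\C)CC(=C)CCCCCCCCCCc1ccccc1 | intermediate (not isolated)
14 | (3E)-4-methyl-6-methylidene-16-phenylhexadec-3-enoic acid | OC(=O)C/C=C(\C)CC(=C)CCCCCCCCCCc1ccccc1 | intermediate
15 | rac-3-hydroperoxy-4-methylidene-6-(10-phenyldecyl)hept-6-enoic acid | OC(=O)CC(OO)C(=C)CC(=C)CCCCCCCCCCc1ccccc1 | intermediate
16 | (3R)-3-hydroperoxy-4-methylidene-6-(10-phenyldecyl)hept-6-enoic acid | OC(=O)C[C@@H](OO)C(=C)CC(=C)CCCCCCCCCCc1ccccc1 | intermediate (precursor of the key step)
17 | 2-[(3R,6R)-6-[(acetyloxymercurio)methyl]-4-methylidene-6-(10-phenyldecyl)-1,2-dioxan-3-yl]acetic acid | CC(=O)O[Hg]C[C@@]1(CCCCCCCCCCc2ccccc2)CC(=C)[C@@H](CC(O)=O)OO1 | intermediate (not isolated)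
18 | (3R,4aR,7aR)-3,4a-bis[(acetyloxymercurio)methyl]-3-(10-phenyldecyl)tetrahydro-3H-furo[3,2-c][1,2]dioxin-6(4H)-one | CC(=O)O[Hg]C[C@@]1(CCCCCCCCCCc2ccccc2)C[C@@]2(C[Hg]OC(C)=O)OC(=O)C[C@H]2OO1 | intermediate (product of the key step)
19 | (3R,4aR,7aR)-3,4a-dimethyl-3-(10-phenyldecyl)tetrahydro-3H-furo[3,2-c][1,2]dioxin-6(4H)-one, cis-fused | C[C@@]1(CCCCCCCCCCc2ccccc2)C[C@@]2(C)OC(=O)C[C@H]2OO1 | target

Total step count: 9. Longest linear sequence: 9 steps (1 to 19).

Steps most likely to fail

Step 8 (key step, the only step beyond established practice). The lactone may close before the dioxane on the face that cannot fuse cis, the facial preference at C6 may be low, or the allylic hydroperoxide may break down under mercury activation before it cyclises. The fallback closes one ring at a time with known reactions, sets out from 16 and comes back at 19. Treatment of 16 with Me3SiCHN2 in toluene–MeOH gives methyl (3R)-3-hydroperoxy-4-methylidene-6-(10-phenyldecyl)hept-6-enoate F1, in which only the hydroperoxide can cyclise. Cycloperoxymercuration with Hg(OAc)2 (1 equiv) in CH2Cl2 gives the dioxane mercurial ester F2, and NaBH4 reduces it to methyl 2-[(3R,6R)-6-methyl-4-methylidene-6-(10-phenyldecyl)-1,2-dioxan-3-yl]acetate F3, at which stage a C6 epimer can be removed. LiOH in aqueous THF gives the dioxane acid F4. Iodolactonisation (I2, NaHCO3, MeCN, 0 °C) then closes the cis-fused lactone on the exocyclic alkene to give the iodomethyl lactone F5, and Bu3SnH with Et3B/air at 0 °C replaces iodine by hydrogen to give 19.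

Step 6. Hydrogen transfer from C2 (leading to the conjugated tertiary hydroperoxide) or from C5 may outrun transfer from the C4 methyl group, so that too little of 15 forms. The fallback gives up the hydroperoxy acid and makes the O–O bond last; it sets out from 14 and comes back at 19. Iodolactonisation of 14 (I2, NaHCO3, MeCN–H2O), in which the carboxylate opens the iodonium ion at the more substituted C4, gives the racemic iodolactone F6. DBU eliminates hydrogen iodide to give the racemic butenolide F7, and preparative HPLC on a chiral phase gives (5R)-5-methyl-5-(2-methylidene-12-phenyldodecyl)furan-2(5H)-one F8. Mukaiyama–Isayama hydroperoxysilylation (Co(thd)2 cat., thd = 2,2,6,6-tetramethylheptane-3,5-dionate, O2, Et3SiH, ClCH2CH2Cl) of the remaining 1,1-disubstituted alkene gives the tertiary triethylsilyl peroxide F9 as both C6 epimers. HCl in MeOH frees the hydroperoxide F10, and Et2NH in CF3CH2OH closes the dioxane by intramolecular oxa-Michael addition to the butenolide on the face of the side arm. This gives 19 together with its C6 epimer F11, which is removed by chromatography.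

Step 9. The CH2 radical at C6 lies β to the peroxide and may attack the O–O bond (epoxide formation with loss of the dioxane) faster than it is reduced, and aqueous base may open the lactone. The fallback sets out from 18 and comes back at 19. Brominolysis (Br2, KBr, MeOH–CH2Cl2, 0 °C) converts 18 into the bis(bromomethyl) compound F12. Both C–Br bonds are then reduced in concentrated Bu3SnH (Et3B/air, 0 °C), where the high concentration of hydrogen donor in a neutral, homogeneous medium should favour reduction over ring opening.

Further compounds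
F1 | step 8 | methyl (3R)-3-hydroperoxy-4-methylidene-6-(10-phenyldecyl)hept-6-enoate | COC(=O)C[C@@H](OO)C(=C)CC(=C)CCCCCCCCCCc1ccccc1
F2 | step 8 | methyl 2-[(3R,6R)-6-[(acetyloxymercurio)methyl]-4-methylidene-6-(10-phenyldecyl)-1,2-dioxan-3-yl]acetate | CC(=O)O[Hg]C[C@@]1(CCCCCCCCCCc2ccccc2)CC(=C)[C@@H](CC(=O)OC)OO1
F3 | step 8 | methyl 2-[(3R,6R)-6-methyl-4-methylidene-6-(10-phenyldecyl)-1,2-dioxan-3-yl]acetate | C[C@@]1(CCCCCCCCCCc2ccccc2)CC(=C)[C@@H](CC(=O)OC)OO1
F4 | step 8 | 2-[(3R,6R)-6-methyl-4-methylidene-6-(10-phenyldecyl)-1,2-dioxan-3-yl]acetic acid | C[C@@]1(CCCCCCCCCCc2ccccc2)CC(=C)[C@@H](CC(O)=O)OO1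
F5 | step 8 | (3R,4aR,7aR)-4a-(iodomethyl)-3-methyl-3-(10-phenyldecyl)tetrahydro-3H-furo[3,2-c][1,2]dioxin-6(4H)-one | C[C@@]1(CCCCCCCCCCc2ccccc2)C[C@@]2(CI)OC(=O)C[C@H]2OO1
F6 | step 6 | rac-(4S,5R)-4-iodo-5-methyl-5-(2-methylidene-12-phenyldodecyl)oxolan-2-one (iodine cis to the C5 methyl; one enantiomer drawn) | O=C1C[C@H](I)[C@@](C)(CC(=C)CCCCCCCCCCc2ccccc2)O1
F7 | step 6 | rac-5-methyl-5-(2-methylidene-12-phenyldodecyl)furan-2(5H)-one | C=C(CCCCCCCCCCc1ccccc1)CC1(C)OC(=O)C=C1
F8 | step 6 | (5R)-5-methyl-5-(2-methylidene-12-phenyldodecyl)furan-2(5H)-one | C=C(CCCCCCCCCCc1ccccc1)C[C@@]1(C)OC(=O)C=C1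
F9 | step 6 | (5R)-5-methyl-5-[2-methyl-12-phenyl-2-(triethylsilylperoxy)dodecyl]furan-2(5H)-one (both epimers at the peroxide carbon) | CC[Si](CC)(CC)OOC(C)(CCCCCCCCCCc1ccccc1)C[C@@]1(C)OC(=O)C=C1
F10 | step 6 | (5R)-5-(2-hydroperoxy-2-methyl-12-phenyldodecyl)-5-methylfuran-2(5H)-one (both epimers at the peroxide carbon) | OOC(C)(CCCCCCCCCCc1ccccc1)C[C@@]1(C)OC(=O)C=C1
F11 | step 6 | (3S,4aR,7aR)-3,4a-dimethyl-3-(10-phenyldecyl)tetrahydro-3H-furo[3,2-c][1,2]dioxin-6(4H)-one (C6 epimer of 19, ring position 3) | C[C@]1(CCCCCCCCCCc2ccccc2)C[C@@]2(C)OC(=O)C[C@H]2OO1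
F12 | step 9 | (3R,4aR,7aR)-3,4a-bis(bromomethyl)-3-(10-phenyldecyl)tetrahydro-3H-furo[3,2-c][1,2]dioxin-6(4H)-one | BrC[C@@]1(CCCCCCCCCCc2ccccc2)C[C@@]2(CBr)OC(=O)C[C@H]2OO1
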